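A direct plan would sulfate apigenin A1 at O-7 and O-4' to the disulfate A2 and would then turn C3–H of the intact flavone into C3–OSO3H with a trivalent-iodine/SO3 reagent by way of a 2,3-cyclic sulfate A3.
Its weakest steps would be:
(a) the oxidative C3–H sulfoxylation, a vinylic C–H functionalisation without precedent on a chromone, in which the electron-poor C2=C3 bond would have to beat the electron-rich ring A (C-6/C-8 beside the free 5-OH) for the iodine electrophile;
(b) the collapse of A3, which would have to ionise only at C-2 and lose H-3 without hydrolysis or loss of sulfate;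
(c) the partial sulfation of A1, after which two labile aryl sulfate salts would have to survive an oxidation and ion-pair chromatography.

The route would rest on cutting ring C at O1–C8a and C4–C4a: O-1 and C-4 are neighbours on ring A, with the C-5 oxygen next to C-4a, which is the pattern an aryne takes up. Ring A would enter as 3,5-bis(benzyloxy)benzyne and atoms O1–C2–C3–C4 as an α-benzyloxy-β-methoxycinnamic acid that already carries O-3 and ring B. In one operation the aryne would insert into the acid C(acyl)–O bond and the phenoxide set free would close the pyranone by addition–elimination. C-3 is thus oxygenated before any ring exists: no flavone C–H oxidation, no oxidant near sulfate esters, and all three sulfates are put on last, onto kaempferol itself.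

Key step: step 6

Assumption: the target is drawn as the free tris(hydrogen sulfate); it would be isolated as its tripotassium salt and set free as the acid on a cation-exchange resin only when needed.

Step 1
Reactants: 1 methyl 2-(benzyloxy)acetate; 2 4-(benzyloxy)benzoyl chloride
Product: 3 methyl 2-(benzyloxy)-3-[4-(benzyloxy)phenyl]-3-oxopropanoate (racemic)
Conditions: 1 (2.1 equiv), LiN(iPr)2 (2.1 equiv), THF, −78 °C; then 2 (1.0 equiv), −78→0 °C; aq. NH4Cl
Reagents that add atoms: none
Why: Crossed Claisen acylation of the lithium enolate of the glycolate ester by the aroyl chloride, in which the second equivalent of enolate takes up the more acidic product and so stops double acylation; the C-2 stereocentre is racemic and disappears in step 2.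

Step 2
Reactants: 3 methyl 2-(benzyloxy)-3-[4-(benzyloxy)phenyl]-3-oxopropanoate
Product: 4 methyl 2-(benzyloxy)-3-[4-(benzyloxy)phenyl]-3-methoxyprop-2-enoate (E/Z mixture)
Conditions: Me2SO4 (1.3 equiv), Cs2CO3 (1.5 equiv), DMF, 0→25 °C
Reagents that add atoms: dimethyl sulfate, COS(=O)(=O)OC
Why: O-alkylation of a β-keto ester enolate, favoured by the cesium counter-ion in a dipolar aprotic solvent, the hard sulfate electrophile and the fully substituted α-carbon; the alkene geometry is of no consequence because both isomers converge in step 6.

Step 3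
Reactants: 4 methyl 2-(benzyloxy)-3-[4-(benzyloxy)phenyl]-3-methoxyprop-2-enoate
Product: 5 2-(benzyloxy)-3-[4-(benzyloxy)phenyl]-3-methoxyprop-2-enoic acid (E/Z mixture)
Conditions: LiOH·H2O (3 equiv), THF/MeOH/H2O, 40 °C; then cold dilute HCl to pH 4, immediate extraction
Reagents that add atoms: lithium hydroxide, [Li+].[OH-]
Why: Saponification of the methyl ester by acyl–oxygen cleavage; the β-carbon is fully substituted and donor-deactivated, so hydroxide should attack the ester carbonyl, and a cold, weakly acidic work-up should spare the enol ether.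

Step 4
Reactants: 6 3,5-bis(benzyloxy)phenol
Product: 7 2-bromo-3,5-bis(benzyloxy)phenol
Conditions: NBS (1.0 equiv), CH2Cl2, −78→0 °C
Reagents that add atoms: N-bromosuccinimide, O=C1CCC(=O)N1Br
Why: Electrophilic aromatic bromination of a phloroglucinol diether, delivered in a non-polar solvent at low temperature ortho to the hydrogen-bonding free hydroxyl (two equivalent positions); any 4-bromo isomer would be removed by chromatography.

Step 5
Reactants: 7 2-bromo-3,5-bis(benzyloxy)phenol
Product: 10 3,5-bis(benzyloxy)-2-(trimethylsilyl)phenyl trifluoromethanesulfonate, via aryl trimethylsilyl ether 8 (not isolated), via lithium 2-silylphenoxide 9 (not isolated)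
Conditions: HMDS, THF, 70 °C, then evaporation; n-BuLi (1.1 equiv), THF, −100 °C; Tf2O (1.2 equiv), −100→25 °C
Reagents that add atoms: hexamethyldisilazane, C[Si](C)(C)N[Si](C)(C)C; trifluoromethanesulfonic anhydride, O=S(=O)(OS(=O)(=O)C(F)(F)F)C(F)(F)F
Why: O-silylation, bromine–lithium exchange and 1,3-O→C silyl shift (retro-Brook rearrangement) place silicon on the carbon that bore bromine, and the lithium phenoxide is trapped as the triflate, the standard sequence to ortho-silylaryl triflates; exchange at −100 °C should outrun benzylic deprotonation of the ethers.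

Step 6
Reactants: 5 2-(benzyloxy)-3-[4-(benzyloxy)phenyl]-3-methoxyprop-2-enoic acid; 10 3,5-bis(benzyloxy)-2-(trimethylsilyl)phenyl trifluoromethanesulfonate
Product: 13 3,5,7-tris(benzyloxy)-2-[4-(benzyloxy)phenyl]-4H-chromen-4-one (kaempferol tetrabenzyl ether), via bis(benzyloxy)benzyne 11 (not isolated), via ortho-hydroxyaryl enone 12 (not isolated)
Conditions: 10 (1.5 equiv), CsF (4 equiv), THF, 125 °C, sealed tube
Reagents that add atoms: none
Why: Fluoride removes the silyl group of 10 and triflate leaves to give aryne 11, to which the carboxylate of 5 adds at the aryne carbon remote from the neighbouring benzyloxy group, so that the aryl anion sits ortho to that σ-withdrawing oxygen (the usual outcome for 3-alkoxyarynes) and O-1 and C-4 end up at C-8a and C-4a with the ether oxygens at C-5 and C-7. The aryl anion then attacks the ester carbonyl through a four-membered alkoxide that opens to the ortho-acyl phenoxide 12, a net insertion of the aryne into the C(acyl)–O bond. The phenoxide closes ring C by 6-endo-trig conjugate addition to the β-carbon of the enone and loss of methoxide (addition–elimination), which gives the pyranone at the flavonol oxidation level with O-3 in place; the adduct is a freely rotating enolate, so both alkene isomers of 5 converge. The closest known reaction type is the fluoride-induced C–O insertion of arynes into carboxylic acids, which gives chromanones from cinnamic acids, flavones from arylpropiolic acids and xanthones from 2-halobenzoic acids by the same insertion and ring-closure sequence. No stereocentre is formed. The step needs regioselective addition to the aryne, secured by the benzyloxy group beside the triple bond, and acyl transfer faster than protonation or conjugate addition of the aryl anion, favoured by dry conditions at high temperature and by the fully substituted, donor-bearing β-carbon.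

Step 7
Reactants: 13 3,5,7-tris(benzyloxy)-2-[4-(benzyloxy)phenyl]-4H-chromen-4-one
Product: 14 kaempferol (3,5,7-trihydroxy-2-(4-hydroxyphenyl)-4H-chromen-4-one)
Conditions: H2 (1 atm), Pd/C (palladium on carbon, 10%), THF/MeOH, 25 °C
Reagents that add atoms: none
Why: Hydrogenolysis of the four benzyl ethers over palladium on carbon; the tetrasubstituted C2=C3 bond of the cross-conjugated pyranone should not be reduced at 1 atm and room temperature.

Step 8
Reactants: 14 kaempferol
Product: 15 kaempferol 3,7,4'-tri-O-sulfate
Conditions: SO3·pyridine (3.6 equiv), pyridine, 0→25 °C; aq. KHCO3, C18 then Sephadex LH-20 (tripotassium salt); Dowex 50W (H+ form), 0 °C, for the acid form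
Reagents that add atoms: sulfur trioxide–pyridine complex, O=S(=O)([O-])[n+]1ccccc1
Why: O-sulfation with an SO3–amine complex should take the 7-, 4'- and 3-hydroxyls in that order, whereas the 5-OH, locked in its six-membered hydrogen bond to C4=O, should not react with a small excess at room temperature.

## Compound list

1 | methyl 2-(benzyloxy)acetate | COC(=O)COCc1ccccc1 | starting material
2 | 4-(benzyloxy)benzoyl chloride | O=C(Cl)c1ccc(OCc2ccccc2)cc1 | starting material
3 | methyl 2-(benzyloxy)-3-[4-(benzyloxy)phenyl]-3-oxopropanoate (racemic) | COC(=O)C(OCc1ccccc1)C(=O)c1ccc(OCc2ccccc2)cc1 | intermediate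
4 | methyl 2-(benzyloxy)-3-[4-(benzyloxy)phenyl]-3-methoxyprop-2-enoate (E/Z mixture, geometry not defined) | COC(=O)C(OCc1ccccc1)=C(OC)c1ccc(OCc2ccccc2)cc1 | intermediate
5 | 2-(benzyloxy)-3-[4-(benzyloxy)phenyl]-3-methoxyprop-2-enoic acid (E/Z mixture, geometry not defined) | OC(=O)C(OCc1ccccc1)=C(OC)c1ccc(OCc2ccccc2)cc1 | intermediate
6 | 3,5-bis(benzyloxy)phenol | Oc1cc(OCc2ccccc2)cc(OCc2ccccc2)c1 | starting material
7 | 2-bromo-3,5-bis(benzyloxy)phenol | Oc1cc(OCc2ccccc2)cc(OCc2ccccc2)c1Br | intermediate
8 | [3,5-bis(benzyloxy)-2-bromophenoxy]trimethylsilane | C[Si](C)(C)Oc1cc(OCc2ccccc2)cc(OCc2ccccc2)c1Br | intermediate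
9 | lithium 3,5-bis(benzyloxy)-2-(trimethylsilyl)phenoxide | [Li+].[O-]c1cc(OCc2ccccc2)cc(OCc2ccccc2)c1[Si](C)(C)C | intermediate
10 | 3,5-bis(benzyloxy)-2-(trimethylsilyl)phenyl trifluoromethanesulfonate | C[Si](C)(C)c1c(OCc2ccccc2)cc(OCc2ccccc2)cc1OS(=O)(=O)C(F)(F)F | intermediate
11 | 3,5-bis(benzyloxy)benzyne (3,5-bis(benzyloxy)-1,2-didehydrobenzene) | C1#CC(OCc2ccccc2)=CC(OCc2ccccc2)=C1 | intermediate
12 | 1-[2,4-bis(benzyloxy)-6-hydroxyphenyl]-2-(benzyloxy)-3-[4-(benzyloxy)phenyl]-3-methoxyprop-2-en-1-one (present as its cesium phenoxide; E/Z mixture) | COC(=C(OCc1ccccc1)C(=O)c1c(O)cc(OCc2ccccc2)cc1OCc1ccccc1)c1ccc(OCc2ccccc2)cc1 | intermediate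
13 | 3,5,7-tris(benzyloxy)-2-[4-(benzyloxy)phenyl]-4H-chromen-4-one | O=c1c(OCc2ccccc2)c(-c2ccc(OCc3ccccc3)cc2)oc2cc(OCc3ccccc3)cc(OCc3ccccc3)c12 | intermediate
14 | kaempferol | O=c1c(O)c(-c2ccc(O)cc2)oc2cc(O)cc(O)c12 | intermediate
15 | kaempferol 3,7,4'-tri-O-sulfate | O=c1c(OS(=O)(=O)O)c(-c2ccc(OS(=O)(=O)O)cc2)oc2cc(OS(=O)(=O)O)cc(O)c12 | target

Total step count: 8. Longest linear sequence: 6 steps (steps 1, 2, 3, 6, 7, 8); the aryne precursor (steps 4 and 5) joins at step 6.

Steps most likely to fail:

Step 6. The aryl anion may be protonated before the acyl group migrates (an aryl ester would result), the carboxylate may add to the aryne with poor regioselectivity, or acid 5 may degrade at 125 °C. The fallback would set out from β-keto ester 3 and use no aryne. Compound 3 would be heated with commercial phloroglucinol (benzene-1,3,5-triol) in diphenyl ether at 240 °C or under microwave heating. This Mentzer-type thermal chromone condensation (acylation of the phenol by the ester, closure of a phenolic oxygen onto the aryl ketone, loss of water) would give 3-(benzyloxy)-2-[4-(benzyloxy)phenyl]-5,7-dihydroxy-4H-chromen-4-one F1. Hydrogenolysis of F1 (H2, Pd/C, THF/MeOH) would give kaempferol 14, where the route is rejoined before step 8.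

Step 2. The ambident enolate may be methylated at carbon and give a quaternary α-methyl keto ester. The fallback would set out from 3 under acid, where no enolate is involved. HC(OMe)3, MeOH and catalytic TsOH at 60 °C would give the dimethyl ketal methyl 2-(benzyloxy)-3-[4-(benzyloxy)phenyl]-3,3-dimethoxypropanoate F2. Acid-catalysed loss of methanol from F2 (catalytic TsOH, toluene, reflux with distillation of methanol) would give enol ether 4, where the route is rejoined.

Step 8. Sulfation may stop at the 7,4'-disulfate, reach O-5, or give polyanionic mixtures that resist separation. The fallback would set out from 14 and install protected sulfates. 2,2,2-Trichloroethyl chlorosulfate (3.3 equiv), Et3N and DMAP in THF at 0→25 °C would give the neutral kaempferol 3,7,4'-tris(2,2,2-trichloroethyl sulfate) F3, which can be purified on silica gel. Zinc dust and ammonium formate in methanol would then remove the three trichloroethyl groups by reductive fragmentation and give 15.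

Further compounds
F1 | step 6 | 3-(benzyloxy)-2-[4-(benzyloxy)phenyl]-5,7-dihydroxy-4H-chromen-4-one | O=c1c(OCc2ccccc2)c(-c2ccc(OCc3ccccc3)cc2)oc2cc(O)cc(O)c12
F2 | step 2 | methyl 2-(benzyloxy)-3-[4-(benzyloxy)phenyl]-3,3-dimethoxypropanoate (racemic) | COC(=O)C(OCc1ccccc1)C(OC)(OC)c1ccc(OCc2ccccc2)cc1
F3 | step 8 | kaempferol 3,7,4'-tris(2,2,2-trichloroethyl sulfate) | O=c1c(OS(=O)(=O)OCC(Cl)(Cl)Cl)c(-c2ccc(OS(=O)(=O)OCC(Cl)(Cl)Cl)cc2)oc2cc(OS(=O)(=O)OCC(Cl)(Cl)Cl)cc(O)c12
A1 | direct plan | apigenin | O=c1cc(-c2ccc(O)cc2)oc2cc(O)cc(O)c12
A2 | direct plan | apigenin 7,4'-di-O-sulfate | O=c1cc(-c2ccc(OS(=O)(=O)O)cc2)oc2cc(OS(=O)(=O)O)cc(O)c12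
A3 | direct plan | cis-2,3-cyclic sulfate adduct of A2 (racemic, one enantiomer drawn) | O=C1c2c(O)cc(OS(=O)(=O)O)cc2O[C@]2(c3ccc(OS(=O)(=O)O)cc3)OS(=O)(=O)O[C@H]12
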